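## Assumptions
- The target has no stereocentres, so the "single enantiomer" requirement is trivially met.
- Orsellinic acid is taken as commercially available.
- Vilsmeier formylation of the tris(benzyloxy)toluene occurs at the methyl/OBn-flanked C–H, as it does for 3,5-dimethoxytoluene.

## Retrosynthesis
- The target is a tridepside (A–B–C) with two aryl ester bonds. Disconnecting both gives three benzoic acid units: A = 2,4,5-trihydroxy-6-methylbenzoyl, B = 2-methoxy-4-hydroxy-6-methylbenzoyl, C = orsellinic acid.
- The route builds C→B→A. Ring C is used as its boron-masked salicylate, so its 4-OH is the only free nucleophile. This is the proposed new step.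
- All three benzene rings come from commercial aromatics (orcinol, methyl orsellinate, orsellinic acid). The only ring work is ring A's oxygenation and carboxylation, by iterative formylation, Dakin oxidation and Pinnick oxidation.
- Benzyl groups protect ring A's three OH groups and ring B's 4-OH. A last hydrogenolysis and boronate hydrolysis deliver the target.

## Route

**Step 1**
Reactants: 1 orcinol (5-methylbenzene-1,3-diol)
Product: 2 3,5-bis(benzyloxy)toluene
Conditions: BnBr (2.2 equiv), K2CO3, DMF, 60 °C
Reagents that add atoms: benzyl bromide, BrCc1ccccc1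
Why: Williamson O-benzylation of both phenols.

**Step 2**
Reactants: 2
Product: 3 2,4-bis(benzyloxy)-6-methylbenzaldehyde
Conditions: POCl3, DMF, 0→50 °C; then aq. NaOAc
Reagents that add atoms: DMF, O=CN(C)C (formyl carbon); water, O (aldehyde oxygen on iminium hydrolysis)
Why: Vilsmeier–Haack formylation goes at the position flanked by Me and OBn (ortho to one OBn, para to the other), not at the position between the two OBn groups.

**Step 3**
Reactants: 3
Product: 4 2,4-bis(benzyloxy)-6-methylphenol
Conditions: (i) mCPBA, NaHCO3, CH2Cl2, 0 °C→rt; (ii) K2CO3, MeOH, rt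
Reagents that add atoms: mCPBA, OOC(=O)c1cccc(Cl)c1 (oxygen source)
Why: Dakin-type Baeyer–Villiger oxidation of an electron-rich o/p-alkoxybenzaldehyde gives the aryl formate by aryl migration, and methanolysis releases the phenol. This installs the future C5–O.

**Step 4**
Reactants: 4
Product: 5 2,3,5-tris(benzyloxy)toluene
Conditions: BnBr, K2CO3, DMF, rt, N2
Reagents that add atoms: benzyl bromide, BrCc1ccccc1
Why: Williamson O-benzylation of the phenol.

**Step 5**
Reactants: 5
Product: 6 2,4,5-tris(benzyloxy)-6-methylbenzaldehyde
Conditions: POCl3, DMF, 0→45 °C; then aq. NaOAc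
Reagents that add atoms: DMF, O=CN(C)C; water, O
Why: Vilsmeier formylation at the only activated, less hindered C–H (para to the 4-OBn, ortho to the 2-OBn, flanked by Me), not the position between two OBn groups.

**Step 6**
Reactants: 6
Product: 7 2,4,5-tris(benzyloxy)-6-methylbenzoic acid
Conditions: NaClO2, NaH2PO4, 2-methyl-2-butene, t-BuOH/H2O, rt
Reagents that add atoms: sodium chlorite, [O-][Cl]=O (oxygen source)
Why: Pinnick oxidation tolerates hindered, electron-rich aldehydes, and the alkene scavenges HOCl to prevent ring chlorination.

**Step 7**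
Reactants: 7
Product: 8 2,4,5-tris(benzyloxy)-6-methylbenzoyl chloride
Conditions: (COCl)2, cat. DMF, CH2Cl2, 0 °C→rt; concentrate and use at once
Reagents that add atoms: oxalyl chloride, O=C(Cl)C(=O)Cl (chlorine)
Why: a Vilsmeier-type acid chloride formation. The hindered 2,6-disubstituted acid chloride is a robust acylating agent.

**Step 8**
Reactants: 9 methyl orsellinate (methyl 2,4-dihydroxy-6-methylbenzoate)
Product: 10 methyl 4-(benzyloxy)-2-hydroxy-6-methylbenzoate
Conditions: BnBr (1.05 equiv), K2CO3, acetone, reflux
Reagents that add atoms: benzyl bromide, BrCc1ccccc1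
Why: the 4-OH is more acidic and more exposed, while the 2-OH is chelated to the ester C=O, so alkylation is regioselective.

**Step 9**
Reactants: 10
Product: 11 methyl 4-(benzyloxy)-2-methoxy-6-methylbenzoate
Conditions: MeI, K2CO3, DMF, 50 °C
Reagents that add atoms: iodomethane, CI
Why: O-methylation of the remaining chelated phenol installs the 2'-OMe.

**Step 10**
Reactants: 11
Product: 12 4-(benzyloxy)-2-methoxy-6-methylbenzoic acid
Conditions: KOH (10 equiv), EtOH/H2O 4:1, reflux, 48 h; then HCl
Reagents that add atoms: potassium hydroxide, [K+].[OH-] (carboxylate oxygen); HCl, Cl (protonation)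
Why: saponification of the hindered 2,6-disubstituted methyl ester. The benzyl and methyl aryl ethers are base-stable.

**Step 11**
Reactants: 12
Product: 13 4-(benzyloxy)-2-methoxy-6-methylbenzoyl chloride
Conditions: (COCl)2, cat. DMF, CH2Cl2, 0 °C→rt; concentrate
Reagents that add atoms: oxalyl chloride, O=C(Cl)C(=O)Cl
Why: standard acid chloride formation.

**Step 12**
Reactants: 14 orsellinic acid (2,4-dihydroxy-6-methylbenzoic acid)
Product: 15 2-phenyl-7-hydroxy-5-methyl-4H-1,3,2-benzodioxaborin-4-one
Conditions: PhB(OH)2 (1.1 equiv), toluene, Dean–Stark reflux (or 4 Å MS)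
Reagents that add atoms: phenylboronic acid, OB(O)c1ccccc1
Why: salicylic acids condense with arylboronic acids to give cyclic acyloxy-aryloxy boranes. This masks the COOH and 2-OH in one operation and leaves the 4-OH free.

**Step 13**
Reactants: 13 acid chloride of ring B; 15 boron-masked orsellinic acid
Product: 16 aryl ester of 15 with 4-(benzyloxy)-2-methoxy-6-methylbenzoic acid (B–C depside, boronate retained)
Conditions: Et3N, cat. DMAP, anhydrous CH2Cl2, 0 °C→rt; non-aqueous workup (filter salts, concentrate); used without chromatography
Reagents that add atoms: none (the two substrates combine, with loss of HCl)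
Why: Proposed new method: the B(aryl)-bridged six-membered chelate ties up the carboxylate and the chelated 2-O, and its electron-withdrawing boron–acyloxy group makes the 4-OH the only nucleophilic and most acidic site. It should be acylated selectively by the hindered acid chloride, so no ring-C benzyl ester and no hindered ester cleavage is needed. The closest known reactions are the transient boronate protection of α-hydroxy acids and diols and boron-directed regioselective acylation. Salicylate boronate masking has not been used to make depsides.

**Step 14**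
Reactants: 16
Product: 17 B–C depside boronate with free ring-B 4-OH
Conditions: H2 (1 atm), 10% Pd/C, EtOAc, rt (no alcohol solvent, to keep the boronate)
Reagents that add atoms: none (H2 only adds hydrogen)
Why: catalytic hydrogenolysis of the aryl benzyl ether. The aryl ester and the boronate survive.

**Step 15**
Reactants: 8 ring-A acid chloride; 17
Product: 18 fully protected tridepside (A–B–C, boronate retained)
Conditions: Et3N, cat. DMAP, CH2Cl2, 0 °C→rt; non-aqueous workup
Reagents that add atoms: none (the two substrates combine, with loss of HCl)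
Why: Schotten–Baumann-type O-acylation of the unhindered ring-B phenol by the acid chloride. Any boronate hydrolysed on workup converges in Step 16.

**Step 16**
Reactants: 18
Product: 19 target
Conditions: H2 (1 atm), 10% Pd/C, THF/MeOH, rt, N2; then H2O; purify by preparative RP-HPLC (acidic eluent)
Reagents that add atoms: water, O (boronate hydrolysis; PhB(OH)2 leaves)
Why: hydrogenolysis removes the three ring-A benzyl ethers, and MeOH/H2O cleaves the labile salicylate boronate to free the 2-OH and CO2H. The aryl esters and the OMe are untouched.

## Compound list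
1 | orcinol | Cc1cc(O)cc(O)c1 | starting material
2 | 3,5-bis(benzyloxy)toluene | Cc1cc(OCc2ccccc2)cc(OCc2ccccc2)c1 | intermediate
3 | 2,4-bis(benzyloxy)-6-methylbenzaldehyde | Cc1cc(OCc2ccccc2)cc(OCc2ccccc2)c1C=O | intermediate
4 | 2,4-bis(benzyloxy)-6-methylphenol | Cc1cc(OCc2ccccc2)cc(OCc2ccccc2)c1O | intermediate
5 | 2,3,5-tris(benzyloxy)toluene | Cc1cc(OCc2ccccc2)cc(OCc2ccccc2)c1OCc1ccccc1 | intermediate
6 | 2,4,5-tris(benzyloxy)-6-methylbenzaldehyde | Cc1c(OCc2ccccc2)c(OCc2ccccc2)cc(OCc2ccccc2)c1C=O | intermediate
7 | 2,4,5-tris(benzyloxy)-6-methylbenzoic acid | Cc1c(OCc2ccccc2)c(OCc2ccccc2)cc(OCc2ccccc2)c1C(=O)O | intermediate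
8 | 2,4,5-tris(benzyloxy)-6-methylbenzoyl chloride | Cc1c(OCc2ccccc2)c(OCc2ccccc2)cc(OCc2ccccc2)c1C(=O)Cl | intermediate
9 | methyl orsellinate | COC(=O)c1c(C)cc(O)cc1O | starting material
10 | methyl 4-(benzyloxy)-2-hydroxy-6-methylbenzoate | COC(=O)c1c(C)cc(OCc2ccccc2)cc1O | intermediate
11 | methyl 4-(benzyloxy)-2-methoxy-6-methylbenzoate | COC(=O)c1c(C)cc(OCc2ccccc2)cc1OC | intermediate
12 | 4-(benzyloxy)-2-methoxy-6-methylbenzoic acid | COc1cc(OCc2ccccc2)cc(C)c1C(=O)O | intermediate
13 | 4-(benzyloxy)-2-methoxy-6-methylbenzoyl chloride | COc1cc(OCc2ccccc2)cc(C)c1C(=O)Cl | intermediate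
14 | orsellinic acid | Cc1cc(O)cc(O)c1C(=O)O | starting material
15 | 2-phenyl-7-hydroxy-5-methyl-4H-1,3,2-benzodioxaborin-4-one | Cc1cc(O)cc2OB(c3ccccc3)OC(=O)c21 | intermediate
16 | B–C depside boronate, 4'-OBn | COc1cc(OCc2ccccc2)cc(C)c1C(=O)Oc1cc(C)c2c(c1)OB(c1ccccc1)OC2=O | intermediate
17 | B–C depside boronate, 4'-OH | COc1cc(O)cc(C)c1C(=O)Oc1cc(C)c2c(c1)OB(c1ccccc1)OC2=O | intermediate
18 | protected A–B–C depside boronate | Cc1c(OCc2ccccc2)c(OCc2ccccc2)cc(OCc2ccccc2)c1C(=O)Oc1cc(C)c(C(=O)Oc2cc(C)c3c(c2)OB(c2ccccc2)OC3=O)c(OC)c1 | intermediate
19 | target | COc1cc(OC(=O)c2c(O)cc(O)c(O)c2C)cc(C)c1C(=O)Oc1cc(C)c(C(=O)O)c(O)c1 | target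

## Totals
- Total steps: 16.
- Longest linear sequence: 9 steps (orcinol → Steps 1–7 → 15 → 16).

## Three steps most likely to fail
1. **Step 13 (proposed new step): boron-masked 4-O-acylation.** The 6-methyl group may strain the chelate or hinder boronate formation, and the boronate may not survive the acylation or workup.
   - Fallback: use benzyl orsellinate (benzyl 2,4-dihydroxy-6-methylbenzoate) in place of 15, with known regioselective 4-O-acylation (the 2-OH is H-bond-differentiated). Then run the same downstream steps, and the final hydrogenolysis also removes the benzyl ester.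
2. **Step 5: Vilsmeier regioselectivity and benzyl-ether tolerance.** The formylation could give the wrong regioisomer (between the two OBn groups) or partly debenzylate.
   - Fallback: reverse the order of carbon and oxygen introduction. Start from methyl orsellinate, make the 2,4-bis(benzyl ether), do a Rieche formylation at C5, then Dakin oxidation, benzylation and saponification to give 7.
3. **Step 3: Dakin oxidation of the electron-rich aldehyde.** Ring over-oxidation or low conversion is possible.
   - Fallback: brominate 2 with NBS at C2, then Pd-catalysed hydroxylation (tBuBrettPhos Pd, KOH, dioxane/H2O) to give phenol 4 without any oxidation of the ring.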